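**Retrosynthetic overview**

- Locants follow the name of the target: side chain C1 (carbinol carbon) to C17, formyl on C4, ring = oxolane-2,5-dione (C2'–C5'). This only ring is closed second to last from the C2'/C5' diacid, and O-desilylation at C1 ends the route.
- The E-enal C3=C4 is cut by a Wittig reaction between an α-formyl ylide (C4–C17) and a C1–C3 aldehyde that already carries the succinate; its syn C1/C3' pair comes from an Evans boron aldol.
- C9–C10 is made by a decarboxylative Ireland–Claisen rearrangement: a geranyl α-sulfonylacetate (C10 = α-carbon) is tethered as its ester to O–C7 of an isopropenyl carbinol (C7–C8(CH3)=C9H2); the C10 sulfone is then removed with Pd/hydride.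
- Enabling feature: the skipped 1,5-diene C7=C8–C9–C10–C11=C12 with the methyl on C8. C9 is the CH2 terminus of a 2-methylallyl unit and C10 an allylic CH2 that can carry SO2Ph and CO2R, so one [3,3] shift forges C9–C10 and sets (E)-C7=C8; no ring takes part.

Key step: step 5

Assumption: the free β-hydroxy anhydride (the target) is taken to be isolable under non-basic, non-nucleophilic conditions; its isomerisation to the γ-lactone acid is treated as the main liability of the endgame.

**Route**

Step 1
Reactants: 1 geranyl bromide [(2E)-1-bromo-3,7-dimethylocta-2,6-diene]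
Product: 2 geranyl phenyl sulfone {[(2E)-3,7-dimethylocta-2,6-dien-1-yl]sulfonyl}benzene
Conditions: PhSO2Na, DMF, rt
Reagents that add atoms: sodium benzenesulfinate, [Na+].[O-]S(=O)c1ccccc1
Why: SN2 S-alkylation of the sulfinate by the primary allylic bromide should give the allylic sulfone with the E olefin (later C11=C12) untouched.

Step 2
Reactants: 3 (3-bromopropoxy)(tert-butyl)dimethylsilane; 4 methacrolein (2-methylprop-2-enal)
Product: 6 rac-6-{[tert-butyl(dimethyl)silyl]oxy}-2-methylhex-1-en-3-ol, via Grignard reagent 5 (not isolated)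
Conditions: Mg, THF, rt to 40 °C; then 4, −78 to 0 °C; aq. NH4Cl
Reagents that add atoms: none
Why: Grignard formation and 1,2-addition to the aldehyde of methacrolein should give the isopropenyl carbinol (C4–C9 of the target); the carbinol centre C7 is left racemic because step 5 destroys it.

Step 3
Reactants: 6 rac-6-{[tert-butyl(dimethyl)silyl]oxy}-2-methylhex-1-en-3-ol
Product: 7 rac-6-{[tert-butyl(dimethyl)silyl]oxy}-2-methylhex-1-en-3-yl 1H-imidazole-1-carboxylate
Conditions: CDI, CH2Cl2, rt
Reagents that add atoms: 1,1'-carbonyldiimidazole, O=C(n1ccnc1)n1ccnc1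
Why: Acyl transfer from CDI to the secondary alcohol should give a stable alkoxycarbonylimidazole whose carbonyl carbon becomes the temporary ester tether (O-acylation).

Step 4
Reactants: 2 geranyl phenyl sulfone; 7 imidazole-1-carboxylate of the isopropenyl carbinol
Product: 9 6-{[tert-butyl(dimethyl)silyl]oxy}-2-methylhex-1-en-3-yl (3E)-4,8-dimethyl-2-(phenylsulfonyl)nona-3,7-dienoate (mixture of diastereomers), via lithiated sulfone 8 (not isolated)
Conditions: 2 (2.2 equiv), n-BuLi (2.2 equiv), THF, −78 °C; then 7 (1.0 equiv), −78 to −20 °C; aq. NH4Cl; excess 2 recovered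
Reagents that add atoms: none
Why: C-acylation of an α-sulfonyl carbanion: the allylic anion reacts at its α-carbon with the imidazolide and the second equivalent of carbanion absorbs the more acidic product, so the α-sulfonyl ester should result as a diastereomer mixture that converges in step 5.

Step 5
Reactants: 9 α-sulfonyl ester (both diastereomers)
Product: 12 tert-butyl(dimethyl){[(4E,8E)-5,9,13-trimethyl-7-(phenylsulfonyl)tetradeca-4,8,12-trien-1-yl]oxy}silane (racemic at the sulfone carbon), via silyl ketene acetal 10 (not isolated), via trimethylsilyl ester 11 (not isolated)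
Conditions: BSA (0.2 equiv), KOAc (0.1 equiv), PhMe, 110 °C
Reagents that add atoms: none
Why: Catalytic BSA/KOAc turns the acidic α-sulfonyl ester into silyl ketene acetal 10, which undergoes an Ireland–Claisen [3,3]-sigmatropic shift through a chair transition state to silyl ester 11, forging C9–C10 and moving the olefin to C7=C8; acetate then desilylates 11, CO2 (the tether carbon) is lost, and the sulfonyl-stabilised allyl anion is protonated at C10 by fresh substrate, which carries the silyl/acetate cycle on. The closest known reaction type is the decarboxylative Claisen rearrangement of allylic arylsulfonylacetates. No ring is closed. The only new stereocentre, C10, is uncontrolled and is erased in step 6, while the new C7=C8 geometry is set by the chair, in which the C6 chain on the carbinol carbon C7 lies pseudo-equatorial, away from the ketene acetal, so that the E olefin should result from either diastereomer of 9. The step needs site selectivity (bond formation at C10 and not at the distal dienolate carbon C12), which the six-membered array O–C7–C8=C9···C10=C(OSi) secures, and it needs the (E)-C11=C12 olefin to stay in place, which should hold because that olefin is not part of the shifting system and sulfonyl allyl anions are protonated preferentially at the α-carbon.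

Step 6
Reactants: 12 allylic sulfone
Product: 13 tert-butyl(dimethyl){[(4E,8E)-5,9,13-trimethyltetradeca-4,8,12-trien-1-yl]oxy}silane
Conditions: PdCl2(dppp) (5 mol%), LiBHEt3, THF, 0 °C
Reagents that add atoms: none
Why: Pd-catalysed reductive desulfonylation: Pd(0) ionises the allylic sulfone to a π-allyl complex and hydride is delivered to the less substituted terminus (C10), so the trisubstituted C11=C12 olefin should stay in place and E.

Step 7
Reactants: 13 silyl ether
Product: 14 (4E,8E)-5,9,13-trimethyltetradeca-4,8,12-trien-1-ol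
Conditions: TBAF, THF, rt
Reagents that add atoms: none
Why: Fluoride cleaves the Si–O bond of the primary silyl ether and leaves the triene untouched (desilylation).

Step 8
Reactants: 14 trienol
Product: 15 (6E,10E)-14-iodo-2,6,10-trimethyltetradeca-2,6,10-triene
Conditions: I2, PPh3, imidazole, CH2Cl2, 0 °C
Reagents that add atoms: iodine, II
Why: Appel-type activation of the primary alcohol as an alkoxyphosphonium ion and SN2 displacement by iodide under neutral conditions should spare the olefins.

Step 9
Reactants: 15 iodide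
Product: 16 triphenyl[(4E,8E)-5,9,13-trimethyltetradeca-4,8,12-trien-1-yl]phosphonium iodide
Conditions: PPh3, MeCN, 80 °C
Reagents that add atoms: triphenylphosphine, c1ccc(cc1)P(c1ccccc1)c1ccccc1
Why: SN2 quaternisation of triphenylphosphine by the primary iodide (phosphonium salt formation).

Step 10
Reactants: 16 phosphonium iodide
Product: 18 (5E,9E)-6,10,14-trimethyl-2-(triphenyl-λ5-phosphanylidene)pentadeca-5,9,13-trienal, via phosphonium ylide 17 (not isolated)
Conditions: KOtBu, THF, 0 °C; then HCO2Et, 0 °C to rt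
Reagents that add atoms: ethyl formate, CCOC=O
Why: Ylide acylation: the non-stabilised ylide is C-formylated by ethyl formate and the acidic α-proton of the acylphosphonium ion is then removed by alkoxide, which should give the stabilised α-formyl ylide carrying the future C4 and its formyl carbon.

Step 11
Reactants: 19 3-[(4-methoxyphenyl)methoxy]propan-1-ol
Product: 20 3-[(4-methoxyphenyl)methoxy]propanal
Conditions: Dess–Martin periodinane, NaHCO3, CH2Cl2, rt
Reagents that add atoms: none
Why: Dess–Martin oxidation of the primary alcohol stops at the aldehyde and tolerates the PMB ether.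

Step 12
Reactants: 21 (4S)-4-benzyl-1,3-oxazolidin-2-one; 22 succinic anhydride (oxolane-2,5-dione)
Product: 25 prop-2-en-1-yl 4-[(4S)-4-benzyl-2-oxo-1,3-oxazolidin-3-yl]-4-oxobutanoate, via lithiated oxazolidinone 23 (not isolated), via lithium carboxylate 24 (not isolated)
Conditions: n-BuLi, THF, −78 °C; 22, −78 to 0 °C; then allyl bromide, DMF, rt
Reagents that add atoms: allyl bromide, C=CCBr
Why: N-acylation of the lithiated oxazolidinone by ring opening of the anhydride, followed by SN2 O-allylation of the carboxylate in the same flask, should give the succinate imide with the distal carboxyl masked as an allyl ester.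

Step 13
Reactants: 25 succinate imide; 20 3-[(4-methoxyphenyl)methoxy]propanal
Product: 27 prop-2-en-1-yl (3S,4R)-3-{[(4S)-4-benzyl-2-oxo-1,3-oxazolidin-3-yl]carbonyl}-4-hydroxy-6-[(4-methoxyphenyl)methoxy]hexanoate, via boron enolate 26 (not isolated)
Conditions: Bu2BOTf, i-Pr2NEt, CH2Cl2, 0 °C; then 20, −78 to 0 °C; pH 7 buffer, MeOH, H2O2
Reagents that add atoms: none
Why: Evans syn aldol: soft enolisation at the imide α-carbon gives the (Z)-boron enolate, and the Zimmerman–Traxler chair with the (S)-benzyl group blocking one enolate face should set both centres together, (4R) = C1 and (3S) = C3' of the target.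

Step 14
Reactants: 27 aldol adduct
Product: 28 prop-2-en-1-yl (3S,4R)-3-{[(4S)-4-benzyl-2-oxo-1,3-oxazolidin-3-yl]carbonyl}-6-[(4-methoxyphenyl)methoxy]-4-[(triethylsilyl)oxy]hexanoate
Conditions: TESOTf, 2,6-lutidine, CH2Cl2, −78 °C
Reagents that add atoms: triethylsilyl trifluoromethanesulfonate, CC[Si](CC)(CC)OS(=O)(=O)C(F)(F)F
Why: O-silylation of the secondary alcohol with the silyl triflate at low temperature; it also blocks lactonisation onto the γ-ester.

Step 15
Reactants: 28 silylated imide
Product: 29 diprop-2-en-1-yl (2S)-2-{(1R)-3-[(4-methoxyphenyl)methoxy]-1-[(triethylsilyl)oxy]propyl}butanedioate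
Conditions: allyl alcohol, n-BuLi, THF, −20 to 0 °C; aq. NH4Cl
Reagents that add atoms: allyl alcohol, C=CCO
Why: Alcoholysis of the N-acyl oxazolidinone: lithium allyloxide attacks the exocyclic imide carbonyl and releases the auxiliary, while exchange at the existing allyl ester is degenerate, so a single diester should result.

Step 16
Reactants: 29 PMB ether
Product: 30 diprop-2-en-1-yl (2S)-2-{(1R)-3-hydroxy-1-[(triethylsilyl)oxy]propyl}butanedioate
Conditions: DDQ, CH2Cl2/pH 7 buffer, 0 °C
Reagents that add atoms: none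
Why: Oxidative PMB removal: DDQ oxidises the electron-rich benzyl ether to an oxocarbenium ion that water hydrolyses, while the TES ether and allyl esters are inert.

Step 17
Reactants: 30 primary alcohol
Product: 31 diprop-2-en-1-yl (2S)-2-{(1R)-3-oxo-1-[(triethylsilyl)oxy]propyl}butanedioate
Conditions: Dess–Martin periodinane, NaHCO3, CH2Cl2, 0 °C to rt; used at once
Reagents that add atoms: none
Why: Dess–Martin oxidation under buffered, non-basic conditions should give the β-silyloxy aldehyde without β-elimination or δ-lactonisation of the alcohol.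

Step 18
Reactants: 18 α-formyl ylide; 31 aldehyde
Product: 32 diprop-2-en-1-yl (2S)-2-{(1R,3E,7E,11E)-4-formyl-8,12,16-trimethyl-1-[(triethylsilyl)oxy]heptadeca-3,7,11,15-tetraen-1-yl}butanedioate
Conditions: PhMe, 90 °C
Reagents that add atoms: none
Why: Wittig reaction of a stabilised ylide: reversible addition leads to the thermodynamically preferred (E)-2-alkyl-2-enal (CHO trans to C2), and the ylide is too weakly basic to epimerise C3' or eliminate the silyloxy group.

Step 19
Reactants: 32 diallyl ester
Product: 33 (2S)-2-{(1R,3E,7E,11E)-4-formyl-8,12,16-trimethyl-1-[(triethylsilyl)oxy]heptadeca-3,7,11,15-tetraen-1-yl}butanedioic acid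
Conditions: Pd(PPh3)4 (5 mol%), PhSO2Na, THF/MeOH, rt; cold aq. NaHSO4
Reagents that add atoms: none
Why: Tsuji–Trost deallylation: Pd(0) ionises both allyl esters to π-allyl complexes that the sulfinate traps irreversibly, a neutral method that should leave the enal, the TES ether and the olefins alone.

Step 20
Reactants: 33 diacid
Product: 34 (3S)-3-{(1R,3E,7E,11E)-4-formyl-8,12,16-trimethyl-1-[(triethylsilyl)oxy]heptadeca-3,7,11,15-tetraen-1-yl}oxolane-2,5-dione
Conditions: DCC, CH2Cl2, 0 °C; filtered and used crude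
Reagents that add atoms: none
Why: Carbodiimide activation of one carboxyl and attack by the neighbouring carboxyl closes the five-membered anhydride (5-exo-trig acyl substitution) under neutral conditions.

Step 21
Reactants: 34 silyl-protected anhydride
Product: 35 (3S)-3-[(1R,3E,7E,11E)-4-formyl-1-hydroxy-8,12,16-trimethylheptadeca-3,7,11,15-tetraen-1-yl]oxolane-2,5-dione
Conditions: HF·pyridine, THF, 0 °C; cold, non-aqueous, non-basic work-up
Reagents that add atoms: none
Why: Acidic fluoride should cleave the secondary TES ether quickly at 0 °C without base or nucleophile, the conditions least likely to trigger acyl transfer from the anhydride to the freed hydroxyl.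

**Compound list**

1 | geranyl bromide, (2E)-1-bromo-3,7-dimethylocta-2,6-diene | CC(C)=CCC/C(C)=C/CBr | starting material
2 | geranyl phenyl sulfone, {[(2E)-3,7-dimethylocta-2,6-dien-1-yl]sulfonyl}benzene | CC(C)=CCC/C(C)=C/CS(=O)(=O)c1ccccc1 | intermediate
3 | (3-bromopropoxy)(tert-butyl)dimethylsilane | BrCCCO[Si](C)(C)C(C)(C)C | starting material
4 | methacrolein, 2-methylprop-2-enal | CC(=C)C=O | starting material
5 | {3-[(tert-butyldimethylsilyl)oxy]propyl}magnesium bromide | CC(C)(C)[Si](C)(C)OCCC[Mg]Br | intermediate (not isolated)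
6 | rac-6-{[tert-butyl(dimethyl)silyl]oxy}-2-methylhex-1-en-3-ol | CC(=C)C(O)CCCO[Si](C)(C)C(C)(C)C | intermediate
7 | rac-6-{[tert-butyl(dimethyl)silyl]oxy}-2-methylhex-1-en-3-yl 1H-imidazole-1-carboxylate | CC(=C)C(OC(=O)n1ccnc1)CCCO[Si](C)(C)C(C)(C)C | intermediate
8 | lithium (2E)-3,7-dimethyl-1-(phenylsulfonyl)octa-2,6-dien-1-ide | [Li+].CC(C)=CCC/C(C)=C/[CH-]S(=O)(=O)c1ccccc1 | intermediate (not isolated)
9 | 6-{[tert-butyl(dimethyl)silyl]oxy}-2-methylhex-1-en-3-yl (3E)-4,8-dimethyl-2-(phenylsulfonyl)nona-3,7-dienoate, diastereomer mixture | CC(C)=CCC/C(C)=C/C(C(=O)OC(CCCO[Si](C)(C)C(C)(C)C)C(C)=C)S(=O)(=O)c1ccccc1 | intermediate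
10 | trimethylsilyl ketene acetal of 9 | CC(C)=CCC/C(C)=C/C(=C(O[Si](C)(C)C)OC(CCCO[Si](C)(C)C(C)(C)C)C(C)=C)S(=O)(=O)c1ccccc1 | intermediate (not isolated)
11 | trimethylsilyl (3E)-2-[(2E)-6-{[tert-butyl(dimethyl)silyl]oxy}-2-methylhex-2-en-1-yl]-4,8-dimethyl-2-(phenylsulfonyl)nona-3,7-dienoate | CC(C)=CCC/C(C)=C/C(C/C(C)=C/CCCO[Si](C)(C)C(C)(C)C)(C(=O)O[Si](C)(C)C)S(=O)(=O)c1ccccc1 | intermediate (not isolated)
12 | tert-butyl(dimethyl){[(4E,8E)-5,9,13-trimethyl-7-(phenylsulfonyl)tetradeca-4,8,12-trien-1-yl]oxy}silane, racemic | CC(C)=CCC/C(C)=C/C(C/C(C)=C/CCCO[Si](C)(C)C(C)(C)C)S(=O)(=O)c1ccccc1 | intermediate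
13 | tert-butyl(dimethyl){[(4E,8E)-5,9,13-trimethyltetradeca-4,8,12-trien-1-yl]oxy}silane | CC(C)=CCC/C(C)=C/CC/C(C)=C/CCCO[Si](C)(C)C(C)(C)C | intermediate
14 | (4E,8E)-5,9,13-trimethyltetradeca-4,8,12-trien-1-ol | CC(C)=CCC/C(C)=C/CC/C(C)=C/CCCO | intermediate
15 | (6E,10E)-14-iodo-2,6,10-trimethyltetradeca-2,6,10-triene | CC(C)=CCC/C(C)=C/CC/C(C)=C/CCCI | intermediate
16 | triphenyl[(4E,8E)-5,9,13-trimethyltetradeca-4,8,12-trien-1-yl]phosphonium iodide | CC(C)=CCC/C(C)=C/CC/C(C)=C/CCC[P+](c1ccccc1)(c1ccccc1)c1ccccc1.[I-] | intermediate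
17 | triphenyl[(4E,8E)-5,9,13-trimethyltetradeca-4,8,12-trien-1-ylidene]-λ5-phosphane | CC(C)=CCC/C(C)=C/CC/C(C)=C/CCC=P(c1ccccc1)(c1ccccc1)c1ccccc1 | intermediate (not isolated)
18 | (5E,9E)-6,10,14-trimethyl-2-(triphenyl-λ5-phosphanylidene)pentadeca-5,9,13-trienal | CC(C)=CCC/C(C)=C/CC/C(C)=C/CCC(C=O)=P(c1ccccc1)(c1ccccc1)c1ccccc1 | intermediate
19 | 3-[(4-methoxyphenyl)methoxy]propan-1-ol | COc1ccc(COCCCO)cc1 | starting material
20 | 3-[(4-methoxyphenyl)methoxy]propanal | COc1ccc(COCCC=O)cc1 | intermediate
21 | (4S)-4-benzyl-1,3-oxazolidin-2-one | O=C1N[C@@H](Cc2ccccc2)CO1 | starting material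
22 | succinic anhydride, oxolane-2,5-dione | O=C1CCC(=O)O1 | starting material
23 | lithium (4S)-4-benzyl-2-oxo-1,3-oxazolidin-3-ide | [Li+].O=C1[N-][C@@H](Cc2ccccc2)CO1 | intermediate (not isolated)
24 | lithium 4-[(4S)-4-benzyl-2-oxo-1,3-oxazolidin-3-yl]-4-oxobutanoate | [Li+].[O-]C(=O)CCC(=O)N1[C@@H](Cc2ccccc2)COC1=O | intermediate (not isolated)
25 | prop-2-en-1-yl 4-[(4S)-4-benzyl-2-oxo-1,3-oxazolidin-3-yl]-4-oxobutanoate | C=CCOC(=O)CCC(=O)N1[C@@H](Cc2ccccc2)COC1=O | intermediate
26 | (Z)-dibutylboron enolate of 25 | C=CCOC(=O)C/C=C(\OB(CCCC)CCCC)N1[C@@H](Cc2ccccc2)COC1=O | intermediate (not isolated)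
27 | prop-2-en-1-yl (3S,4R)-3-{[(4S)-4-benzyl-2-oxo-1,3-oxazolidin-3-yl]carbonyl}-4-hydroxy-6-[(4-methoxyphenyl)methoxy]hexanoate | COc1ccc(COCC[C@@H](O)[C@H](CC(=O)OCC=C)C(=O)N2[C@@H](Cc3ccccc3)COC2=O)cc1 | intermediate
28 | prop-2-en-1-yl (3S,4R)-3-{[(4S)-4-benzyl-2-oxo-1,3-oxazolidin-3-yl]carbonyl}-6-[(4-methoxyphenyl)methoxy]-4-[(triethylsilyl)oxy]hexanoate | COc1ccc(COCC[C@@H](O[Si](CC)(CC)CC)[C@H](CC(=O)OCC=C)C(=O)N2[C@@H](Cc3ccccc3)COC2=O)cc1 | intermediate
29 | diprop-2-en-1-yl (2S)-2-{(1R)-3-[(4-methoxyphenyl)methoxy]-1-[(triethylsilyl)oxy]propyl}butanedioate | COc1ccc(COCC[C@@H](O[Si](CC)(CC)CC)[C@H](CC(=O)OCC=C)C(=O)OCC=C)cc1 | intermediate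
30 | diprop-2-en-1-yl (2S)-2-{(1R)-3-hydroxy-1-[(triethylsilyl)oxy]propyl}butanedioate | OCC[C@@H](O[Si](CC)(CC)CC)[C@H](CC(=O)OCC=C)C(=O)OCC=C | intermediate
31 | diprop-2-en-1-yl (2S)-2-{(1R)-3-oxo-1-[(triethylsilyl)oxy]propyl}butanedioate | O=CC[C@@H](O[Si](CC)(CC)CC)[C@H](CC(=O)OCC=C)C(=O)OCC=C | intermediate
32 | diprop-2-en-1-yl (2S)-2-{(1R,3E,7E,11E)-4-formyl-8,12,16-trimethyl-1-[(triethylsilyl)oxy]heptadeca-3,7,11,15-tetraen-1-yl}butanedioate | CC(C)=CCC/C(C)=C/CC/C(C)=C/CC/C(C=O)=C\C[C@@H](O[Si](CC)(CC)CC)[C@H](CC(=O)OCC=C)C(=O)OCC=C | intermediate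
33 | (2S)-2-{(1R,3E,7E,11E)-4-formyl-8,12,16-trimethyl-1-[(triethylsilyl)oxy]heptadeca-3,7,11,15-tetraen-1-yl}butanedioic acid | CC(C)=CCC/C(C)=C/CC/C(C)=C/CC/C(C=O)=C\C[C@@H](O[Si](CC)(CC)CC)[C@H](CC(=O)O)C(=O)O | intermediate
34 | (3S)-3-{(1R,3E,7E,11E)-4-formyl-8,12,16-trimethyl-1-[(triethylsilyl)oxy]heptadeca-3,7,11,15-tetraen-1-yl}oxolane-2,5-dione | CC(C)=CCC/C(C)=C/CC/C(C)=C/CC/C(C=O)=C\C[C@@H](O[Si](CC)(CC)CC)[C@@H]1CC(=O)OC1=O | intermediate
35 | (3S)-3-[(1R,3E,7E,11E)-4-formyl-1-hydroxy-8,12,16-trimethylheptadeca-3,7,11,15-tetraen-1-yl]oxolane-2,5-dione | CC(C)=CCC/C(C)=C/CC/C(C)=C/CC/C(C=O)=C\C[C@@H](O)[C@@H]1CC(=O)OC1=O | target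

**Step count and risks**

Total step count: 21. Longest linear sequence: 13 steps (steps 2–10, then 18–21).

The three steps most likely to fail:

1. Step 5 (key step). The silyl ketene acetal may form or rearrange sluggishly on this α-alkenyl substrate. Base may move the C11=C12 double bond into conjugation with the sulfone. The chair preference may erode, lowering E-selectivity at C7=C8. The fallback uses known sulfone alkylation, sets out from 2 and from Grignard reagent 5, and returns at 12. Reagent 5 would be cross-coupled with 1-bromo-2-methylprop-1-ene (cat. NiCl2(dppp), THF, Kumada coupling) to give tert-butyl(dimethyl)[(5-methylhex-4-en-1-yl)oxy]silane F1. Allylic oxidation of its (E)-methyl group (cat. SeO2, t-BuOOH, CH2Cl2, then NaBH4) should give (2E)-6-{[tert-butyl(dimethyl)silyl]oxy}-2-methylhex-2-en-1-ol F2. This is converted (CBr4, PPh3, CH2Cl2, 0 °C) into {[(4E)-6-bromo-5-methylhex-4-en-1-yl]oxy}(tert-butyl)dimethylsilane F3. Alkylation of lithiated sulfone 8 (from 2, n-BuLi, THF, −78 °C) with F3 then forms the same C9–C10 bond intermolecularly and gives 12, from which step 6 continues.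

2. Step 21. During or after desilylation the freed C1 hydroxyl may attack the anhydride (intramolecular acyl transfer to the γ-lactone acid), or the anhydride may be opened on work-up. The fallback changes which event comes last; it sets out from 32 and returns at 35. The TES group is removed first (HF·pyridine, THF, 0 °C) to give diprop-2-en-1-yl (2S)-2-[(1R,3E,7E,11E)-4-formyl-1-hydroxy-8,12,16-trimethylheptadeca-3,7,11,15-tetraen-1-yl]butanedioate F4, a hydroxy diester of the same kind as the isolable aldol adduct 27. Deallylation as in step 19 gives (2S)-2-[(1R,3E,7E,11E)-4-formyl-1-hydroxy-8,12,16-trimethylheptadeca-3,7,11,15-tetraen-1-yl]butanedioic acid F5, which is not stored but closed at once with DCC (CH2Cl2, −20 °C). The neighbouring carboxyl should outcompete the hydroxyl for the activated acyl group, so 35 would be formed without ever exposing the anhydride to fluoride or acid.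

3. Step 15. The alkoxide may attack the endocyclic carbamate carbonyl of the hindered imide, or deprotonate the imide α-carbon with loss of the β-silyloxy group or epimerisation. The fallback goes through the free acid, sets out from 28 and returns at 29. Hydrolysis with LiOH/H2O2 (THF/H2O, 0 °C), which is selective for the exocyclic carbonyl, should give (2S,3R)-5-[(4-methoxyphenyl)methoxy]-2-[2-oxo-2-(prop-2-en-1-yloxy)ethyl]-3-[(triethylsilyl)oxy]pentanoic acid F6. O-Alkylation of its carboxylate (allyl bromide, K2CO3, DMF, rt) then gives 29.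

**Further compounds**

F1 | step 5 | tert-butyl(dimethyl)[(5-methylhex-4-en-1-yl)oxy]silane | CC(C)=CCCCO[Si](C)(C)C(C)(C)C
F2 | step 5 | (2E)-6-{[tert-butyl(dimethyl)silyl]oxy}-2-methylhex-2-en-1-ol | OC/C(C)=C/CCCO[Si](C)(C)C(C)(C)C
F3 | step 5 | {[(4E)-6-bromo-5-methylhex-4-en-1-yl]oxy}(tert-butyl)dimethylsilane | BrC/C(C)=C/CCCO[Si](C)(C)C(C)(C)C
F4 | step 21 | diprop-2-en-1-yl (2S)-2-[(1R,3E,7E,11E)-4-formyl-1-hydroxy-8,12,16-trimethylheptadeca-3,7,11,15-tetraen-1-yl]butanedioate | CC(C)=CCC/C(C)=C/CC/C(C)=C/CC/C(C=O)=C\C[C@@H](O)[C@H](CC(=O)OCC=C)C(=O)OCC=C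
F5 | step 21 | (2S)-2-[(1R,3E,7E,11E)-4-formyl-1-hydroxy-8,12,16-trimethylheptadeca-3,7,11,15-tetraen-1-yl]butanedioic acid | CC(C)=CCC/C(C)=C/CC/C(C)=C/CC/C(C=O)=C\C[C@@H](O)[C@H](CC(=O)O)C(=O)O
F6 | step 15 | (2S,3R)-5-[(4-methoxyphenyl)methoxy]-2-[2-oxo-2-(prop-2-en-1-yloxy)ethyl]-3-[(triethylsilyl)oxy]pentanoic acid | COc1ccc(COCC[C@@H](O[Si](CC)(CC)CC)[C@H](CC(=O)OCC=C)C(=O)O)cc1
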